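The data are simulated with made-up constants; noise was put on by code.

I have no constants for this flask, just two runs, and neither of them varies the reagent.

common to all: free catalyst 0.11 mM

| charge | left-handed substrate | right-handed substrate | reagent | remark |
|---|---|---|---|---|
| amber | 20 mM | 20 mM | 60 mM | the very flask that is asked about, followed so far |
| grey | 10 mM | 10 mM | 60 mM | run made earlier |
| flask | 20 mM | 20 mM | 60.0 mM |  |

- amber (time / min: left-handed product / %): 1.50: 24.9; 3.00: 33.5; 5.00: 39.6; 6.00: 39.6; 8.00: 43.2; 10.0: 42.3; 12.0: 44.2
- grey (time / min: left-handed product / %): 2.00: 30.1; 3.00: 34.8; 4.00: 38.7; 6.00: 40.5; 10.0: 45.9; 15.0: 47.9; 25.0: 48.4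

(standard deviation of a reading: 1 percentage point)

1. apparent order in reagent when 30% of the left-handed substrate and right-handed substrate together are converted (percent change of the rate of making left-handed product for one percent more reagent charged)

- free catalyst is single-handed; left-handed substrate and right-handed substrate are mirror images of each other, charged as a racemate, each of them at the stated concentration
- the earlier runs were read with a standard deviation of 1 percentage point
- no earlier run changes the charge of reagent; that part of a forecast is a guess

I take the rate as proportional to reagent, which is a guess. Two versions of the flask can then be solved in the head. If reagent stood still, one percent more charge would give one percent more rate, an order of 1. If reagent left mole for mole with substrate, 30% conversion would cost 12.0 mM and leave 48.0 mM. An extra millimole would then survive whole, and the percent gain would be stretched to 1.25. This is the leverage L, charge over reagent remaining at that conversion.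

The grey run has L = 1.11, yet at 6.00 min amber reads 39.6% and grey 40.5%, within the scatter. Both runs bend alike, with first-order constants falling from 0.46 to 0.15 per minute, so mole-for-mole use does not explain the bend. If catalyst fades or reagent leaks elsewhere, reaching the conversion sooner pays, so my own reckoning goes a little above L.

The forecast differs from my reckoning: it stays at L, saying 1.25, between 0.7 and 1.7, and calls the depletion evidence “weakly determined”.

    reagent + free catalyst + left-handed substrate → free catalyst + left-handed product (k = 1780 M⁻² s⁻¹)
    reagent + free catalyst → spent catalyst (k = 0.00177 M⁻¹ s⁻¹)
    reagent + free catalyst + right-handed substrate → free catalyst + right-handed product (k = 12.7 M⁻² s⁻¹)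
    2 reagent → homo dimer (k = 0.0684 M⁻¹ s⁻¹)

This flask gives 1.4, inside that range. At the start the step to homo dimer uses reagent faster than the step to left-handed product, by a factor of 2.1. At 0.100 h, with left-handed product at 40.0% of both substrates charged, mole-for-mole use gives L = 1.36. Charge over reagent actually standing is 5.46, with reagent at 18.3% of its own charge.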